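## Analysis of the target

Target 32 is the C15 ester of an ent-labdane diol, (3R,5S,9R,10S)-labda-7,13E-diene-3,15-diol, with 30-hydroxytriacontanoic acid. Labdane numbering is used throughout: C1–C10 form the decalin, C11–C16 the side chain, C17 is the methyl on C8, C18/C19 sit on C4, and C20 is the methyl on C10.

Rings A and B are trans-fused. Ring A carries the secondary C3 hydroxyl next to the gem-dimethyl carbon C4. Ring B carries the trisubstituted C7=C8 alkene, and C9 carries the chain C11–C12–C13(C16)=C14–C15–O with an E alkene.

There are four stereocentres, C3, C5, C10 and C9. The 3-OH, C20 and the C9 side chain lie on one face, H5 and H9 on the other. The absolute series is the mirror image of the common labdanes (sclareol type), so the usual terpenoid chiral pool does not fit.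

Sensitive groups are the allylic ester (ionisation, acyl transfer), two acid-labile trisubstituted alkenes (the ring B alkene can move to C8=C17 or C8=C9), three different hydroxyls that must be told apart, and a waxy C30 chain.

The hard part is to close both rings with C5, C10 and C9 set relative to C3, to stop after ring B although C13=C14 sits where a third ring would close, and to put the ring B alkene only at C7=C8.

The feature the strategy is tied to is C8 of ring B. It is an sp2 carbon that carries only the C17 methyl and is flanked by the C7 methylene and the C9 stereocentre. C8 can therefore be a ketone carbon in the key step. C9 then becomes the nucleophilic carbon of an enol silane that ends the ring closure on oxygen, and the C7=C8 alkene and C17 are made afterwards from the ketone.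

## Retrosynthetic reasoning

**Ester C15–O bond (32 ⇒ 31 ⇒ 30 + 29).** The acyl C–O bond is cut last. The two halves are of similar size, and the waxy chain stays out of all skeleton chemistry. The forward reaction must acylate the primary allylic O15 of 30 while O3 and the ω-oxygen are silylated; one fluoride step then frees both. Acid 29 is cut in the middle of its chain into two C15 pieces, 26 and 24, both from the single bromo acid 24 (via 25).

**C8–C17 bond and the C7=C8 alkene (30 ⇐ 23 ⇐ 22 ⇐ 20 ⇐ 19).** The methyl C17 is cut from C8. The alkene position then follows from regioselective enolisation of the C8 ketone toward C7, because C9–H is tertiary and neopentyl. The forward sequence is enol triflate formation and methyl cross-coupling. The gain is that no alkene isomers can form.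

**Key disconnection, C4–C5 and C9–C10 (19 ⇐ 17).** Both rings are opened at the bonds where the alkene carbons C5 and C9 attack the electrophilic carbons C4 and C10. These are the bonds whose formation in one chair–chair array sets C5, C10 and C9 relative to C3 at once. The precursor 17 is an acyclic chain with a single stereocentre, the epoxide carbon C3. C8 is written as a silyl enol ether, so the cascade ends on oxygen and cannot run on to C13=C14. The forward reaction must activate the epoxide without rearrangement, close both rings trans, and terminate on the enol silane.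

**C8–C9 and C11–C12 bonds (17 ⇐ 10 + a two-carbon vinyl anion + 14).** The enol silane is not made by enolising a ketone, which could not distinguish C7 from C9. It is assembled from acylsilane 10 (C8), a vinyl unit (C9, C11) and allylic bromide 14 (C12–C15). The forward reaction is 1,2-addition, silyl shift from carbon to oxygen, and alkylation at the allyl terminus, which fixes both the position and the geometry of the enol ether.

**Acylsilane 10 (10 ⇐ 8 ⇐ 5 + 6; 5 ⇐ 3 ⇐ 2 ⇐ 1).** The C6–C7 bond is cut between an allylic bromide and a silylacetylene, whose two carbons become C7 and the acylsilane carbon C8. The C3 stereocentre is traced to a catalytic asymmetric epoxidation of the distal alkene of 1; the allylic acetate deactivates the other alkene.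

**Bromide 14 (14 ⇐ 13 ⇐ 12 ⇐ 11).** The C12 bromide comes from allylic oxidation of the E methyl of a prenyl ether, which also fixes the 13E geometry.

## Alternatives that were turned down

**Alternative 1:** the textbook route cuts the same two ring bonds on the intact C20 chain. A Lewis acid would cyclise (14R)-14,15-epoxygeranylgeranyl acetate A1 to the hydroxy diene acetate A2, followed by acyl exchange. It was turned down for three reasons.
- After ring B closes, the C8 cation of this substrate has no built-in exit. It can lose a proton from C7, C17 or C9 (three alkene positions of similar energy).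
- The chain holds C13=C14 exactly where a six-membered third ring closes. The allylic acetate lowers the nucleophilicity of that alkene but does not remove it.
- The terminal epoxidation must pick one of three similar distal alkenes.

The route is short (about seven steps), but nothing in A1 secures the two selectivities the target demands, and the saving would be spent separating A2 from its isomers.

**Alternative 2:** a semisynthesis with no ring-forming step, from andrographolide A3. This commercial ent-labdane has C3, C5, C9 and C10 configured as in 32; the key intermediate would be the 14-deoxy butenolide A4. The route would have to do four things.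
- Remove the oxygen at C14.
- Remove the neopentyl primary oxygen at C19.
- Reduce the lactone carbonyl C16 to a methyl while C15 stays an alcohol; after reduction these are two primary allylic oxygens on one alkene.
- Move C8=C17 to C7=C8 without going on to the tetrasubstituted C8=C9 alkene, which thermodynamic control favours.

These are four unrelated functional-group problems, each of several steps, for a total above a dozen steps in which no step is strategic.

**Alternative 3:** an annulation route. A proline-catalysed Robinson annulation gives (R)-Wieland–Miescher ketone A5 and sets C10. Gem-dimethylation at C4, ketone reduction and hydrogenation would give the hydroxy decalone A6 with C3, C5 and C10 in place. C8, C17, the ring B alkene and the whole side chain would then have to be built on the C9 ketone. It was turned down for three reasons.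
- The C9 ketone is neopentyl (next to C10), so additions there are slow.
- The C9 stereocentre would be set late, by addition or reduction at a hindered carbon with no chair transition state to guide it.
- The sequence is linear and well over fifteen steps, and the alkene regiochemistry would in the end again call for a C8 ketone, which the chosen route obtains directly from its key step.

Key step: step 10

Assumption: the acyl chain of the target is read as 30-hydroxytriacontanoyl (carbonyl carbon followed by 29 methylene carbons); this ω-hydroxy acid is treated as not routinely purchasable and is assembled from 15-bromopentadecanoic acid.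

## Route

Step 1
Reactants: 1 geranyl acetate
Product: 2 (6R)-6,7-epoxygeranyl acetate
Conditions: KHSO5 (Oxone), D-fructose-derived Shi ketone (0.3 equiv), K2CO3, Bu4NHSO4, MeCN/CH2(OMe)2/aq. Na2B4O7 buffer (pH 10.5), 0 °C
Reagents that add atoms: potassium peroxymonosulfate, [K+].[O-]S(=O)(=O)OO
Why: Shi epoxidation through a chiral dioxirane; the 6,7-alkene is the electron-rich one because the allylic acetate deactivates the 2,3-alkene, and the spiro transition state of the D-fructose-derived ketone should deliver oxygen to the face that gives the (R)-epoxide, which becomes C3 of 32.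

Step 2
Reactants: 2 (6R)-6,7-epoxygeranyl acetate
Product: 3 (6R)-6,7-epoxygeraniol
Conditions: K2CO3 (cat.), MeOH, 0 °C → rt
Reagents that add atoms: none
Why: Base-catalysed transesterification (methanolysis) of the acetate; the trisubstituted epoxide is inert to K2CO3/MeOH.

Step 3
Reactants: 3 (6R)-6,7-epoxygeraniol
Product: 5 (6R)-6,7-epoxygeranyl bromide, via allylic mesylate 4 (not isolated)
Conditions: MsCl, Et3N, THF, −45 °C; then LiBr, THF, 0 °C
Reagents that add atoms: lithium bromide, [Li+].[Br-]
Why: Mesylation, then SN2 displacement by bromide at the primary allylic carbon at low temperature, which keeps the distant epoxide and the E alkene geometry.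

Step 4
Reactants: 5 (6R)-6,7-epoxygeranyl bromide; 6 tert-butyl(ethynyl)dimethylsilane
Product: 8 tert-butyl{(4E)-7-[(2R)-3,3-dimethyloxiran-2-yl]-5-methylhept-4-en-1-yn-1-yl}dimethylsilane, via alkynylmagnesium bromide 7 (not isolated)
Conditions: 6, EtMgBr, THF, 0 °C → rt; then CuBr·SMe2 (5 mol %), 5, THF, 0 °C → rt
Reagents that add atoms: none
Why: Copper-catalysed SN2 alkynylation of a primary allylic bromide by an alkynyl Grignard reagent gives the skipped enyne; the alkynylcopper species is too soft to open the trisubstituted epoxide, and the E alkene is retained.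

Step 5
Reactants: 8 skipped enyne
Product: 10 (4E)-1-[tert-butyl(dimethyl)silyl]-7-[(2R)-3,3-dimethyloxiran-2-yl]-5-methylhept-4-en-1-one (acylsilane), via alkenylborane 9 (not isolated)
Conditions: Cy2BH (from BH3·SMe2 and cyclohexene), THF, 0 °C → rt; then Me3NO (3.3 equiv), THF, 0 → 60 °C
Reagents that add atoms: trimethylamine N-oxide, C[N+](C)(C)[O-]
Why: Hydroboration–oxidation of a 1-silylalkyne; the bulky dialkylborane adds syn with boron on the silicon-bearing carbon and ignores the trisubstituted alkene, and non-basic oxidation of the C–B bond gives the enol that tautomerises to the acylsilane without Brook-type cleavage.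

Step 6
Reactants: 11 3-methylbut-2-en-1-ol (prenol)
Product: 12 tert-butyl[(3-methylbut-2-en-1-yl)oxy]diphenylsilane
Conditions: TBDPSCl, imidazole, CH2Cl2, 0 °C → rt
Reagents that add atoms: tert-butyl(chloro)diphenylsilane, CC(C)(C)[Si](Cl)(c1ccccc1)c1ccccc1
Why: Silylation of a primary allylic alcohol; the tert-butyldiphenylsilyl ether is chosen to survive the organolithium, Lewis acid and Grignard steps.

Step 7
Reactants: 12 prenyl silyl ether
Product: 13 (2E)-4-{[tert-butyl(diphenyl)silyl]oxy}-2-methylbut-2-en-1-ol
Conditions: SeO2 (cat.), t-BuOOH, salicylic acid (cat.), CH2Cl2, rt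
Reagents that add atoms: tert-butyl hydroperoxide, CC(C)(C)OO
Why: SeO2-mediated allylic hydroxylation (ene reaction, then [2,3]-sigmatropic shift, oxygen relayed from the hydroperoxide) is selective for the E methyl of a trisubstituted alkene, which sets the 13E geometry of 32.

Step 8
Reactants: 13 E allylic alcohol
Product: 14 {[(2E)-4-bromo-3-methylbut-2-en-1-yl]oxy}(tert-butyl)diphenylsilane
Conditions: CBr4, PPh3, 2,6-lutidine (cat.), CH2Cl2, 0 °C
Reagents that add atoms: carbon tetrabromide, BrC(Br)(Br)Br
Why: Appel reaction; SN2 at the primary allylic carbon keeps the E geometry.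

Step 9
Reactants: 10 acylsilane; 14 allylic bromide
Product: 17 tert-butyl{[(2E,6Z,10E)-7-{[tert-butyl(dimethyl)silyl]oxy}-13-[(2R)-3,3-dimethyloxiran-2-yl]-3,11-dimethyltrideca-2,6,10-trien-1-yl]oxy}diphenylsilane, via lithium alkoxide 15 (not isolated), via siloxyallyllithium 16 (not isolated)
Conditions: CH2=CHLi (from Sn(CH=CH2)4 and PhLi, Et2O), Et2O, −78 °C; then 14, THF, −78 → −30 °C
Reagents that add atoms: vinyllithium, [Li]C=C
Why: Acylsilane–vinyllithium–electrophile coupling through a Brook rearrangement; 1,2-addition gives alkoxide 15, the carbon-to-oxygen silyl shift gives the lithium-bridged siloxyallyl anion 16, and SN2 alkylation at its unsubstituted terminus by 14 gives the enol silane with fixed position (C8–O, C8=C9) and Z geometry.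

Step 10
Reactants: 17 acyclic epoxy (Z)-enol silane
Product: 19 (3R,5S,9S,10R)-15-{[tert-butyl(diphenyl)silyl]oxy}-3-hydroxy-17-norlabd-13E-en-8-one, via aluminium alkoxide 18 (not isolated)
Conditions: MeAlCl2 (2 equiv, hexanes), CH2Cl2, −94 → −78 °C; aq. NaHCO3 work-up
Reagents that add atoms: none
Why: This is an epoxide-initiated cationic bicyclization ended by a silyl enol ether (Mukaiyama-type capture of a carbocation); the closest known reaction type is the MeAlCl2-promoted cyclization of epoxy polyenes that end in silyl enol ethers to polycyclic hydroxy ketones. MeAlCl2 binds the epoxide oxygen, and ionisation of the tertiary C4–O bond is assisted by the C5=C10 alkene, which attacks C4 anti to the leaving oxygen, so ring A closes in a 6-endo mode (both alkene carbons and both epoxide carbons end up in the ring). The developing C10 cation is captured by C9 of the enol silane, so ring B closes 6-endo-trig and the charge ends on oxygen; loss of the silyl group (as the silyl chloride or by transfer to O3) leaves the C8 ketone as its aluminium alkoxide 18. C3 keeps the configuration of the epoxide because its C–O bond is never broken. C5 and C10 follow from anti addition across the E alkene in a chair–chair array with the C3 oxygen pseudo-equatorial, which gives the trans ring fusion with H5 anti and C20 syn to the 3-oxygen. C9 is set by the Z geometry of the enol silane in the chair (side chain equatorial, H9 anti to C20), and because C9 is α to the new ketone the equatorial epimer is also the thermodynamic one, so material from any E enol silane converges on the same product. The step needs selectivity for the enol silane over the C13=C14 alkene and the allylic silyl ether: the enol silane is by far the best nucleophile and sits at ring-closing distance from C10, its capture leaves a neutral ketone and no C8 carbocation for a third ring or for alkene isomers, and MeAlCl2 scavenges adventitious acid that would protodesilylate the enol ether.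

Step 11
Reactants: 19 hydroxy ketone
Product: 20 (3R,5S,9S,10R)-3-{[tert-butyl(dimethyl)silyl]oxy}-15-{[tert-butyl(diphenyl)silyl]oxy}-17-norlabd-13E-en-8-one
Conditions: TBSOTf, 2,6-lutidine, CH2Cl2, −78 → 0 °C
Reagents that add atoms: tert-butyldimethylsilyl trifluoromethanesulfonate, CC(C)(C)[Si](C)(C)OS(=O)(=O)C(F)(F)F
Why: Silylation of the hindered equatorial C3 hydroxyl with a silyl triflate; 2,6-lutidine is too weak a base to enolise the ketone, and any material that already carries the silyl group on O3 after step 10 is the same compound 20.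

Step 12
Reactants: 20 silyloxy ketone
Product: 22 (3R,5S,9S,10R)-3-{[tert-butyl(dimethyl)silyl]oxy}-15-{[tert-butyl(diphenyl)silyl]oxy}-17-norlabda-7,13E-dien-8-yl trifluoromethanesulfonate, via potassium enolate 21 (not isolated)
Conditions: KN(SiMe3)2, THF, −78 °C; then PhNTf2, −78 → 0 °C
Reagents that add atoms: N-phenylbis(trifluoromethanesulfonimide), O=S(=O)(N(c1ccccc1)S(=O)(=O)C(F)(F)F)C(F)(F)F
Why: Kinetic enolisation takes a C7 proton (C9–H is tertiary and shielded by C10 and the side chain), and O-triflation fixes the alkene at C7=C8; C9 is not touched.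

Step 13
Reactants: 22 enol triflate
Product: 23 tert-butyl{[(3R,5S,9R,10S)-15-{[tert-butyl(diphenyl)silyl]oxy}labda-7,13E-dien-3-yl]oxy}dimethylsilane
Conditions: MeMgBr, Fe(acac)3 (5 mol %), THF/NMP, −30 → 0 °C
Reagents that add atoms: methylmagnesium bromide, C[Mg]Br
Why: Iron-catalysed Kumada-type cross-coupling of an alkenyl triflate with a methyl Grignard reagent installs C17 with retention of the alkene position; silyl ethers and isolated alkenes are tolerated.

Step 14
Reactants: 24 15-bromopentadecanoic acid
Product: 25 15-bromopentadecan-1-ol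
Conditions: BH3·THF, THF, 0 °C → rt; aqueous work-up
Reagents that add atoms: none
Why: Borane reduces the carboxylic acid (through the acyloxyborane) much faster than it touches a primary alkyl bromide.

Step 15
Reactants: 25 15-bromopentadecan-1-ol
Product: 26 [(15-bromopentadecyl)oxy](tert-butyl)dimethylsilane
Conditions: TBSCl, imidazole, CH2Cl2, rt
Reagents that add atoms: tert-butyl(chloro)dimethylsilane, CC(C)(C)[Si](C)(C)Cl
Why: Standard silylation of a primary alcohol; the silyl ether survives Grignard formation and later serves as the ω-protecting group.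

Step 16
Reactants: 26 silyloxy bromide; 24 15-bromopentadecanoic acid
Product: 29 30-{[tert-butyl(dimethyl)silyl]oxy}triacontanoic acid, via Grignard reagent 27 (not isolated), via chloromagnesium carboxylate 28 (not isolated)
Conditions: 26, Mg, THF, 45 °C; 24, MeMgCl (1.0 equiv), THF, −20 °C; combine, Li2CuCl4 (3 mol %), THF, −20 °C → rt; aq. citric acid work-up
Reagents that add atoms: none
Why: Li2CuCl4-catalysed sp3–sp3 coupling of a primary alkyl Grignard reagent with a primary alkyl bromide; the acid is masked in the flask as its magnesium carboxylate, which is inert at −20 °C, and 15 + 15 carbons give the C30 chain.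

Step 17
Reactants: 23 bis-silyl ether
Product: 30 (3R,5S,9R,10S)-3-{[tert-butyl(dimethyl)silyl]oxy}labda-7,13E-dien-15-ol
Conditions: Bu4NF (1.2 equiv), AcOH (1.2 equiv), THF, 0 °C → rt
Reagents that add atoms: none
Why: Fluoride cleaves the unhindered primary allylic silyl ether far faster than the secondary silyl ether at C3, which is shielded by the C4 gem-dimethyl group; acetic acid buffers the alkoxide.

Step 18
Reactants: 30 allylic alcohol; 29 silyloxy acid
Product: 31 (3R,5S,9R,10S)-3-{[tert-butyl(dimethyl)silyl]oxy}labda-7,13E-dien-15-yl 30-{[tert-butyl(dimethyl)silyl]oxy}triacontanoate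
Conditions: EDC·HCl, DMAP, CH2Cl2, rt
Reagents that add atoms: none
Why: Steglich esterification of the only free hydroxyl (primary, allylic) under near-neutral conditions that do not ionise or isomerise the allylic system.

Step 19
Reactants: 31 bis-silyl ester
Product: 32 (3R,5S,9R,10S)-3-hydroxylabda-7,13E-dien-15-yl 30-hydroxytriacontanoate (CNP0303636.1)
Conditions: HF·pyridine, pyridine, THF, 0 °C → rt
Reagents that add atoms: none
Why: Buffered HF removes both silyl ethers (the hindered one at C3 more slowly) without acyl migration or alkene isomerisation and should give the target.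

## Compound list

1 | geranyl acetate, (2E)-3,7-dimethylocta-2,6-dien-1-yl acetate | CC(C)=CCC/C(C)=C/COC(C)=O | starting material
2 | (6R)-6,7-epoxygeranyl acetate, (2E)-5-[(2R)-3,3-dimethyloxiran-2-yl]-3-methylpent-2-en-1-yl acetate | CC1(C)O[C@@H]1CC/C(C)=C/COC(C)=O | intermediate
3 | (6R)-6,7-epoxygeraniol | CC1(C)O[C@@H]1CC/C(C)=C/CO | intermediate
4 | (6R)-6,7-epoxygeranyl methanesulfonate | CC1(C)O[C@@H]1CC/C(C)=C/COS(C)(=O)=O | intermediate (not isolated)
5 | (6R)-6,7-epoxygeranyl bromide, (3R)-3-[(3E)-5-bromo-3-methylpent-3-en-1-yl]-2,2-dimethyloxirane | CC1(C)O[C@@H]1CC/C(C)=C/CBr | intermediate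
6 | tert-butyl(ethynyl)dimethylsilane | C#C[Si](C)(C)C(C)(C)C | starting material
7 | {[tert-butyl(dimethyl)silyl]ethynyl}magnesium bromide | Br[Mg]C#C[Si](C)(C)C(C)(C)C | intermediate (not isolated)
8 | tert-butyl{(4E)-7-[(2R)-3,3-dimethyloxiran-2-yl]-5-methylhept-4-en-1-yn-1-yl}dimethylsilane | CC1(C)O[C@@H]1CC/C(C)=C/CC#C[Si](C)(C)C(C)(C)C | intermediate
9 | dicyclohexyl{(1Z,4E)-1-[tert-butyl(dimethyl)silyl]-7-[(2R)-3,3-dimethyloxiran-2-yl]-5-methylhepta-1,4-dien-1-yl}borane | CC1(C)O[C@@H]1CC/C(C)=C/C/C=C(/B(C1CCCCC1)C1CCCCC1)[Si](C)(C)C(C)(C)C | intermediate (not isolated)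
10 | (4E)-1-[tert-butyl(dimethyl)silyl]-7-[(2R)-3,3-dimethyloxiran-2-yl]-5-methylhept-4-en-1-one | CC1(C)O[C@@H]1CC/C(C)=C/CCC(=O)[Si](C)(C)C(C)(C)C | intermediate
11 | 3-methylbut-2-en-1-ol (prenol) | CC(C)=CCO | starting material
12 | tert-butyl[(3-methylbut-2-en-1-yl)oxy]diphenylsilane | CC(C)=CCO[Si](c1ccccc1)(c1ccccc1)C(C)(C)C | intermediate
13 | (2E)-4-{[tert-butyl(diphenyl)silyl]oxy}-2-methylbut-2-en-1-ol | OC/C(C)=C/CO[Si](c1ccccc1)(c1ccccc1)C(C)(C)C | intermediate
14 | {[(2E)-4-bromo-3-methylbut-2-en-1-yl]oxy}(tert-butyl)diphenylsilane | BrC/C(C)=C/CO[Si](c1ccccc1)(c1ccccc1)C(C)(C)C | intermediate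
15 | lithium (6E)-3-[tert-butyl(dimethyl)silyl]-9-[(2R)-3,3-dimethyloxiran-2-yl]-7-methylnona-1,6-dien-3-olate (both C3 epimers) | [Li+].CC1(C)O[C@@H]1CC/C(C)=C/CCC([O-])(C=C)[Si](C)(C)C(C)(C)C | intermediate (not isolated)
16 | [(2Z,6E)-3-{[tert-butyl(dimethyl)silyl]oxy}-9-[(2R)-3,3-dimethyloxiran-2-yl]-7-methylnona-2,6-dien-1-yl]lithium | CC1(C)O[C@@H]1CC/C(C)=C/CC/C(O[Si](C)(C)C(C)(C)C)=C/C[Li] | intermediate (not isolated)
17 | tert-butyl{[(2E,6Z,10E)-7-{[tert-butyl(dimethyl)silyl]oxy}-13-[(2R)-3,3-dimethyloxiran-2-yl]-3,11-dimethyltrideca-2,6,10-trien-1-yl]oxy}diphenylsilane | CC1(C)O[C@@H]1CC/C(C)=C/CC/C(O[Si](C)(C)C(C)(C)C)=C/CC/C(C)=C/CO[Si](c1ccccc1)(c1ccccc1)C(C)(C)C | intermediate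
18 | chloro(methyl)aluminium O3-alkoxide of hydroxy ketone 19 | O=C1CC[C@@H]2C(C)(C)[C@H](O[Al](C)Cl)CC[C@@]2(C)[C@@H]1CC/C(C)=C/CO[Si](c1ccccc1)(c1ccccc1)C(C)(C)C | intermediate (not isolated)
19 | (3R,5S,9S,10R)-15-{[tert-butyl(diphenyl)silyl]oxy}-3-hydroxy-17-norlabd-13E-en-8-one (3-OH, C20 and the C9 chain on one face; H5 and H9 on the other) | O=C1CC[C@@H]2C(C)(C)[C@H](O)CC[C@@]2(C)[C@@H]1CC/C(C)=C/CO[Si](c1ccccc1)(c1ccccc1)C(C)(C)C | intermediate
20 | (3R,5S,9S,10R)-3-{[tert-butyl(dimethyl)silyl]oxy}-15-{[tert-butyl(diphenyl)silyl]oxy}-17-norlabd-13E-en-8-one | O=C1CC[C@@H]2C(C)(C)[C@H](O[Si](C)(C)C(C)(C)C)CC[C@@]2(C)[C@@H]1CC/C(C)=C/CO[Si](c1ccccc1)(c1ccccc1)C(C)(C)C | intermediate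
21 | potassium C7-enolate of ketone 20 | [K+].[O-]C1=CC[C@@H]2C(C)(C)[C@H](O[Si](C)(C)C(C)(C)C)CC[C@@]2(C)[C@@H]1CC/C(C)=C/CO[Si](c1ccccc1)(c1ccccc1)C(C)(C)C | intermediate (not isolated)
22 | (3R,5S,9S,10R)-3-{[tert-butyl(dimethyl)silyl]oxy}-15-{[tert-butyl(diphenyl)silyl]oxy}-17-norlabda-7,13E-dien-8-yl trifluoromethanesulfonate | FC(F)(F)S(=O)(=O)OC1=CC[C@@H]2C(C)(C)[C@H](O[Si](C)(C)C(C)(C)C)CC[C@@]2(C)[C@@H]1CC/C(C)=C/CO[Si](c1ccccc1)(c1ccccc1)C(C)(C)C | intermediate
23 | tert-butyl{[(3R,5S,9R,10S)-15-{[tert-butyl(diphenyl)silyl]oxy}labda-7,13E-dien-3-yl]oxy}dimethylsilane | CC1=CC[C@@H]2C(C)(C)[C@H](O[Si](C)(C)C(C)(C)C)CC[C@@]2(C)[C@@H]1CC/C(C)=C/CO[Si](c1ccccc1)(c1ccccc1)C(C)(C)C | intermediate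
24 | 15-bromopentadecanoic acid | OC(=O)CCCCCCCCCCCCCCBr | starting material
25 | 15-bromopentadecan-1-ol | OCCCCCCCCCCCCCCCBr | intermediate
26 | [(15-bromopentadecyl)oxy](tert-butyl)dimethylsilane | CC(C)(C)[Si](C)(C)OCCCCCCCCCCCCCCCBr | intermediate
27 | (15-{[tert-butyl(dimethyl)silyl]oxy}pentadecyl)magnesium bromide | CC(C)(C)[Si](C)(C)OCCCCCCCCCCCCCCC[Mg]Br | intermediate (not isolated)
28 | chloromagnesium 15-bromopentadecanoate | Cl[Mg]OC(=O)CCCCCCCCCCCCCCBr | intermediate (not isolated)
29 | 30-{[tert-butyl(dimethyl)silyl]oxy}triacontanoic acid | CC(C)(C)[Si](C)(C)OCCCCCCCCCCCCCCCCCCCCCCCCCCCCCC(=O)O | intermediate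
30 | (3R,5S,9R,10S)-3-{[tert-butyl(dimethyl)silyl]oxy}labda-7,13E-dien-15-ol | CC1=CC[C@@H]2C(C)(C)[C@H](O[Si](C)(C)C(C)(C)C)CC[C@@]2(C)[C@@H]1CC/C(C)=C/CO | intermediate
31 | (3R,5S,9R,10S)-3-{[tert-butyl(dimethyl)silyl]oxy}labda-7,13E-dien-15-yl 30-{[tert-butyl(dimethyl)silyl]oxy}triacontanoate | CC1=CC[C@@H]2C(C)(C)[C@H](O[Si](C)(C)C(C)(C)C)CC[C@@]2(C)[C@@H]1CC/C(C)=C/COC(=O)CCCCCCCCCCCCCCCCCCCCCCCCCCCCCO[Si](C)(C)C(C)(C)C | intermediate
32 | (3R,5S,9R,10S)-3-hydroxylabda-7,13E-dien-15-yl 30-hydroxytriacontanoate (CNP0303636.1) | CC1=CC[C@@H]2C(C)(C)[C@H](O)CC[C@@]2(C)[C@@H]1CC/C(C)=C/COC(=O)CCCCCCCCCCCCCCCCCCCCCCCCCCCCCO | target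

## Step count and least certain steps

Total step count: 19. Longest linear sequence: 13 steps (steps 1–5, 9–13, 17–19); steps 6–8 and 14–16 are side branches.

**Step 10 (key step).** The most likely failures are three. The Lewis-acid-bound epoxide may rearrange by hydride shift before the alkene engages. The cascade may stop after ring A by loss of a proton from the C10 cation. The enol ether may be protodesilylated before ring B closes. All three arise because the tertiary epoxonium species lives long if chair folding of the chain is slow, and because the enol silane is the most acid-labile group present.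

Fallback, from 17 back to 23, using a trisubstituted alkene as terminator with the methyl installed before ring closure:
- The enol silane is exchanged for an enol triflate with retention of position and geometry (CsF, PhNTf2, DME) to give the acyclic (2E,6Z,10E)-enol triflate F1.
- Iron-catalysed methylation (MeMgBr, Fe(acac)3, −30 °C) gives the (14R)-14,15-epoxygeranylgeranyl silyl ether F2.
- Alkene-terminated bicyclization of F2 with a Lewis acid (InBr3, CH2Cl2, −20 °C) gives the 3-hydroxy-7,13-diene silyl ether F3, after chromatographic removal of material from other proton losses and from further ring closure.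
- Silylation of O3 (TBSOTf, 2,6-lutidine) returns to 23.

**Step 9.** The ambident siloxyallyl anion 16 may be alkylated at the oxygen-bearing carbon instead of the terminus, the silyl shift may be incomplete in ether, or SN2′ attack on 14 may compete. The bulky silyl group and the lithium aggregate state control these ratios, and they are sensitive to solvent.

Fallback, from 5 and 14 back to 17, building the regiodefined enol silane by conjugate reduction instead of by an allyl anion:
- Bromide 5 alkylates the lithium enolate of N-methoxy-N-methylacetamide (LiN(iPr)2, THF, −78 °C) to give the Weinreb amide F4.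
- Vinylmagnesium bromide converts F4 into the vinyl ketone F5.
- Bromide 14 and vinylmagnesium bromide (CuBr·SMe2 cat.) give the skipped diene F6.
- Cross-metathesis of F5 with F6 (second-generation Grubbs catalyst, RuCl2(=CHPh)(PCy3)(H2IMes), CH2Cl2, 40 °C) gives the E-enone F7.
- Conjugate reduction of F7 with [(Ph3P)CuH]6 in the presence of TBSCl traps the enolate on oxygen as the (Z)-enol silane 17.

**Step 5.** The hydroboration may go with the wrong regiochemistry, with boron on the carbon remote from the bulky silyl group, and the acylsilane may be cleaved during oxidation.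

Fallback, from 5 back to 10, by enolate alkylation instead of alkyne hydroboration:
- Ethyl vinyl ether is lithiated (t-BuLi) and silylated (TBSCl) to give tert-butyl(1-ethoxyethenyl)dimethylsilane F8.
- Mild acid hydrolysis of F8 gives 1-[tert-butyl(dimethyl)silyl]ethan-1-one F9.
- The lithium enolate of F9 (LiN(iPr)2, THF, −78 °C) is alkylated by allylic bromide 5 at C6 to give acylsilane 10.

**Step 17.** The two silyl ethers may not be discriminated well: the O3 silyl group may be partly lost, or cleavage at O15 may be incomplete. The selectivity rests only on the steric difference between the two sites.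

Fallback, from 23 to 32, relying on selective acylation instead of selective desilylation:
- Both silyl groups are removed (HF·pyridine, THF, rt) to give (3R,5S,9R,10S)-labda-7,13E-diene-3,15-diol F10.
- Steglich acylation of F10 with 29 at 0 °C takes the primary allylic hydroxyl in preference to the secondary C3 hydroxyl next to the gem-dimethyl carbon, to give the mono-ester F11.
- HF·pyridine removes the remaining ω-silyl group and gives 32.

## Further compounds

F1 | step 10 | (2E,6Z,10E)-1-{[tert-butyl(diphenyl)silyl]oxy}-13-[(2R)-3,3-dimethyloxiran-2-yl]-3,11-dimethyltrideca-2,6,10-trien-7-yl trifluoromethanesulfonate | CC1(C)O[C@@H]1CC/C(C)=C/CC/C(OS(=O)(=O)C(F)(F)F)=C/CC/C(C)=C/CO[Si](c1ccccc1)(c1ccccc1)C(C)(C)C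
F2 | step 10 | tert-butyl{[(2E,6E,10E)-13-[(2R)-3,3-dimethyloxiran-2-yl]-3,7,11-trimethyltrideca-2,6,10-trien-1-yl]oxy}diphenylsilane | CC1(C)O[C@@H]1CC/C(C)=C/CC/C(C)=C/CC/C(C)=C/CO[Si](c1ccccc1)(c1ccccc1)C(C)(C)C
F3 | step 10 | (3R,5S,9R,10S)-15-{[tert-butyl(diphenyl)silyl]oxy}labda-7,13E-dien-3-ol | CC1=CC[C@@H]2C(C)(C)[C@H](O)CC[C@@]2(C)[C@@H]1CC/C(C)=C/CO[Si](c1ccccc1)(c1ccccc1)C(C)(C)C
F4 | step 9 | (4E)-7-[(2R)-3,3-dimethyloxiran-2-yl]-N-methoxy-N,5-dimethylhept-4-enamide | CC1(C)O[C@@H]1CC/C(C)=C/CCC(=O)N(C)OC
F5 | step 9 | (6E)-9-[(2R)-3,3-dimethyloxiran-2-yl]-7-methylnona-1,6-dien-3-one | CC1(C)O[C@@H]1CC/C(C)=C/CCC(=O)C=C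
F6 | step 9 | tert-butyl{[(2E)-3-methylhexa-2,5-dien-1-yl]oxy}diphenylsilane | C=CC/C(C)=C/CO[Si](c1ccccc1)(c1ccccc1)C(C)(C)C
F7 | step 9 | (2E,5E,10E)-1-{[tert-butyl(diphenyl)silyl]oxy}-13-[(2R)-3,3-dimethyloxiran-2-yl]-3,11-dimethyltrideca-2,5,10-trien-7-one | CC1(C)O[C@@H]1CC/C(C)=C/CCC(=O)/C=C/C/C(C)=C/CO[Si](c1ccccc1)(c1ccccc1)C(C)(C)C
F8 | step 5 | tert-butyl(1-ethoxyethenyl)dimethylsilane | C=C(OCC)[Si](C)(C)C(C)(C)C
F9 | step 5 | 1-[tert-butyl(dimethyl)silyl]ethan-1-one | CC(=O)[Si](C)(C)C(C)(C)C
F10 | step 17 | (3R,5S,9R,10S)-labda-7,13E-diene-3,15-diol | CC1=CC[C@@H]2C(C)(C)[C@H](O)CC[C@@]2(C)[C@@H]1CC/C(C)=C/CO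
F11 | step 17 | (3R,5S,9R,10S)-3-hydroxylabda-7,13E-dien-15-yl 30-{[tert-butyl(dimethyl)silyl]oxy}triacontanoate | CC1=CC[C@@H]2C(C)(C)[C@H](O)CC[C@@]2(C)[C@@H]1CC/C(C)=C/COC(=O)CCCCCCCCCCCCCCCCCCCCCCCCCCCCCO[Si](C)(C)C(C)(C)C
A1 | alternative 1 | (14R)-14,15-epoxy-(2E,6E,10E)-geranylgeranyl acetate | CC1(C)O[C@@H]1CC/C(C)=C/CC/C(C)=C/CC/C(C)=C/COC(C)=O
A2 | alternative 1 | (3R,5S,9R,10S)-3-hydroxylabda-7,13E-dien-15-yl acetate | CC1=CC[C@@H]2C(C)(C)[C@H](O)CC[C@@]2(C)[C@@H]1CC/C(C)=C/COC(C)=O
A3 | alternative 2 | andrographolide | C=C1CC[C@@H]2[C@](C)(CO)[C@H](O)CC[C@@]2(C)[C@@H]1C/C=C1\[C@H](O)COC1=O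
A4 | alternative 2 | 14-deoxyandrographolide (3,19-dihydroxy-ent-labda-8(17),13-dien-16,15-olide) | C=C1CC[C@@H]2[C@](C)(CO)[C@H](O)CC[C@@]2(C)[C@@H]1CCC1=CCOC1=O
A5 | alternative 3 | (R)-Wieland–Miescher ketone, (8aR)-8a-methyl-3,4,8,8a-tetrahydronaphthalene-1,6(2H,7H)-dione | C[C@@]12CCC(=O)C=C1CCCC2=O
A6 | alternative 3 | 3-hydroxy-4,4,10-trimethyl-trans-decal-9-one (labdane numbering; C3, C5 and C10 configured as in 32) | O=C1CCC[C@@H]2C(C)(C)[C@H](O)CC[C@@]12C
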